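The numbers in the tables are calculated with constants of no real substance; scatter was added.

What we look for in the earlier runs is something that stays put from one flask to the next: how much product one catalyst makes in an hour.

| setting | eta | delta | theta | flask |
|---|---|---|---|---|
| solid substrate | 0.10 M | 0.10 M | 0.050 M | 0.10 M |
| gas phase | 4 mM (held) | 4 mM (held) | 4 mM (held) | 4.0 mM (held) |
| catalyst | 0.049 mol% | 0.2 mol% | 0.098 mol% | 0.098 mol% |
| remark | run made earlier | run made earlier | run made earlier |  |
| time |  |  |  | 5.0 h |

- eta (time / h: product / %): 0.333: 0.6; 1.00: 0.1; 2.00: 1.4; 3.00: 3.6; 4.00: 3.8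
- delta (time / h: product / %): 0.833: 3.1; 1.50: 4.1; 2.50: 8.5; 3.00: 10.7; 4.00: 13.5
- theta (time / h: product / %): 0.333: 0.5; 0.667: 1.1; 1.00: 1.5; 2.00: 3.8; 4.00: 5.6

(each reading ± 0.5 percentage points)

- given per volume of solution although it is solid: solid substrate
- what was read earlier has a scatter of 0.5 percentage points, one standard deviation
- at the start none of the gas phase is in solution
- at the start none of the solid substrate is in solution

- product at 5.0 h, in percent of the solid substrate charged
- concentration of dissolved gas in solution at 5.0 h, in percent of saturation

The last readings give 16.9 h⁻¹ in delta, 19.4 h⁻¹ in eta and 14.3 h⁻¹ in theta, each carrying the scatter of 0.5 percentage points. We keep delta's figure, from the highest reading, as the turnover frequency, product per catalyst per hour. A steady pace integrates to a straight line: percent product is turnover frequency times loading times time.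

Turn the question round: the new flask leaves that line if the solid substrate runs out or [dissolved gas] falls away. At this pace the charge would last 60.5 h, far beyond the 5.0 h asked. Delta made product at 3.38 mM h⁻¹ over its run, and the flask at this pace makes 1.65 mM h⁻¹, half of that. So we commit to 8.27% product and [dissolved gas] close to saturation.

The forecast gives 8.5% and 92%, reasoning: “The reaction is therefore roughly zero order in the solid”. Its product figure lies 0.23 points above ours.

The flask gives 8.61% and 95.8%, so the forecast holds. For the product to move by 5 points, the catalyst loading moved alone would have to stand at 0.04 mol% or 0.16 mol%, or the time at 2.20 h or 7.80 h. Read back, the result is a turnover frequency of 17.6 h⁻¹.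

    gas phase ⇌ dissolved gas, rate k1*(csat - [dissolved gas]) (kL = 0.615 min⁻¹)
    starting material + dissolved gas + catalyst → catalyst + product (k = 7430 M⁻² min⁻¹)
    solid substrate ⇌ starting material, rate k3*(cs3 - [starting material]) while solid is left; crystals form when [starting material] > cs3 (solubility = 11.0 mM, k = 0.0914 min⁻¹)
    2 dissolved gas → homo dimer (k = 2.52 M⁻¹ min⁻¹)

Read at 20 h, the same flask should hold 33.1% by our turnover frequency. The computed result is 35.4%.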